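## Structural features

The target is a cycloheptane (C1–C7) trans-fused along C1–C2 to an α-methylene-γ-butyrolactone. C1 carries the lactone oxygen, C2 carries the lactone carbon Cα, and C3 is the only ring methylene. C4 (secondary OH), C5 (CH3), C6 (tertiary OH plus an (E)-crotonyl ketone), C7 ((R)-2-methylbutanoate), C1 and C2 form an unbroken chain of six stereocentres, and a seventh lies in the ester side chain. With the ring drawn so that C1 to C7 runs clockwise, C1–O, C5–CH3 and C6–OH are α, while C2–Cα, C4–OH, the crotonyl group and C7–O are β. Every pair of neighbouring oxygens is therefore trans, and C1–O and C4–O lie on opposite faces, so a single oxygen bridge across the ring cannot stand for both. Several groups are fragile: the methylene lactone and the enone are Michael acceptors, the tertiary α-ketol can undergo an acyloin shift under base, the α-branched ester can epimerise or migrate to a free neighbouring hydroxyl, and C4–OH can add to either acceptor. The real difficulty is the crowded C5–C6–C7–C1 sector around the fully substituted C6, together with telling four oxygen functions apart and bringing in both acceptors late. The key step exploits C2, the one ring stereocentre without a heteroatom: when C2 is a plain CH2, its β hydrogen stands 1,5 to a carbene placed on the C1 oxygen, so C2–Cα and the lactone ring can be made in one operation after all oxygenated centres are in place.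

## Logic of the disconnections

**27 ⇒ 26 ⇒ 25.** The two O–Si bonds and the Cα=CH2 bond are cut first. The exocyclic methylene is the most electrophilic group, so it should exist for one step only. This removes the need for a lactone enolate. The forward olefination needs an α-phosphonate on the lactone and a base weak enough to spare the enone and both esters.

**25 ⇒ 24.** C2–Cα is cut, which opens the lactone ring. C2 becomes a CH2, and the bicycle reduces to a monocyclic cycloheptane whose stereocentres are all oxygen- or methyl-bearing. The forward step must choose C2–H over C7–H and, at C2, the β hydrogen over the α hydrogen.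

**24 ⇒ 23 ⇒ 20 + 21 (through 22) ⇒ 18 + 19.** The diazo nitrogen, the C7–O acyl bond and the C1–O acyl bond are cut. This reduces the problem to one trans-diol and two purchased acids. The two hydroxyls of 18 must differ enough in hindrance to be acylated in turn, the open C1–OH first and the neopentyl-like C7–OH second.

**18 ⇒ 17 ⇒ 16.** C1–O and C7–O are cut back to a C1=C7 alkene. Two stereocentres are traded for one face selection and one regioselective anti opening. The oxidant must attack the β face, and water must attack C1.

**16 ⇒ 14 (through 15) ⇒ 12 + 13.** The enone Cα=Cβ bond is cut. The crotonyl group reduces to an acetyl group that has only one enolisable position. The forward aldol and elimination must be finished before any ester is present.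

**12 ⇒ 11 ⇒ 8 + 9 (through 10).** The bond from C6 to its acyl carbon is cut. The quaternary carbinol becomes a ring ketone plus an acetyl anion equivalent. The addition must be 1,2 and must come from the β face.

**8 ⇒ 7.** The C1=C7 bond is cut, which turns the ring into an acyclic dienone with only two stereocentres. The closure must tolerate an electron-poor vinyl ketone as one of its two partners.

**7 ⇒ 6 ⇒ 5 ⇒ 4 ⇒ 1 + 2 (through 3).** The C6–C7 bond (vinyl transfer to an amide) and the C4–C5 bond (aldol) are cut. All absolute configuration then comes from one auxiliary-controlled syn aldol. The syn relationship in the chain is what appears as trans C4–O/C5–CH3 on the ring.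

## Other disconnections considered

**Alternative 1:** The cut is C2–C3, made while the ring is still a tetrahydrofuran whose oxygen joins C4 and C7.

- **Forward step.** The allyl vinyl ether contained in a 2-methylene-5-alkenyltetrahydrofuran undergoes a thermal [3,3] shift. C2–C3 forms, O–C7 breaks, and the cycloheptenone A1 results, with a C4 ketone and a C1=C7 alkene.
- **In its favour.** The shift is concerted and suprafacial, so C2 follows stereospecifically from the alkene geometry and the C7 configuration, and the two-carbon arm of the lactone is already attached. On control of C2 this plan is the better one, because the chosen route must tell two diastereotopic hydrogens apart.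
- **On a par.** A1 and 16 are both C1=C7 cycloheptenes next to a quaternary C6 and face the same trans-dioxygenation.
- **Against it.** The substrate is a fully substituted tetrahydrofuran carrying an acid-labile exocyclic enol ether, and the enol ether geometry forces a strained, boat-like array that calls for strong heating. After A1 much remains:
  - stereoselective reduction at C4;
  - raising the C6 arm from the CH2O level to the crotonyl ketone, which needs several redox and C–C steps;
  - oxidation of the C2 arm and lactonisation;
  - α-methylenation through a lactone enolate, a strongly basic step next to an enone and an epimerisable ester.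
- **Step economy.** The count after ring formation should clearly exceed that of the chosen plan.

**Alternative 2:** The cuts are C1–C7 and C4–C5.

- **Forward step.** An alkoxy-substituted silyloxyallyl cation adds across the 2,5-positions of a 3-substituted furan and gives the oxabicycle A2.
- **In its favour.** Two C–C bonds, the carbocycle and four stereocentres arise at once, with absolute control from the 1-phenylethyl group, so on convergence it is the better plan. It is also better at C2, since hydrogenation of C2=C3 from the bridge face should place the acetate arm β, trans to C1–O.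
- **Against it.**
  - The bridge holds C1–O and C4–O on one face, whereas the target has them on opposite faces.
  - In A2, C1 and C7 match the target, but C4 and C5 both have the opposite configuration, so one inversion and one epimerisation to the less stable position are needed.
  - A nucleophile should approach the C6 ketone from the bridge face, which would put the acyl group α and the hydroxyl β, again the reverse of what is required.
  - The bridge carries one oxygen for two carbinol carbons, so one C–O bond must be rebuilt after opening.
  - Two unsymmetrical partners raise an orientation problem.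
- **Wider consequence.** The same argument rules out any furan-derived oxabicycle as the source of 24.
- **Step economy.** The fast start is likely to be used up by corrections at C4, C5 and C6. The chosen plan never inverts a centre.

**Alternative 3:** The cuts are C6–C7 and C7–C1.

- **Forward step.** A silylated diazomethane adds to the Lewis-acid-activated ketone of trans-dihydrocarvone A3. The CH2 α-carbon migrates with loss of N2, and protodesilylation gives the cycloheptanone A4.
- **In its favour.** In very few steps a cheap terpene of the (2S,5S) series delivers the seven-membered ring, C2 and C5 in the correct absolute sense, and all three lactone carbons. On the opening moves it is the better plan.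
- **Against it.**
  - A4 holds one oxygen where the target needs four on the ring and two more in the lactone.
  - C7 can be reached through enol chemistry, but C1 and C4 are unactivated methylenes β to the ketone.
  - Desaturation routes to these positions would erase C5 or endanger C2.
  - The isopropenyl methyl group must be taken to the acid level.
  - The ketone still needs the stereocontrolled acyl addition.
- **Mechanism.** The migration itself is dependable. The later untethered C–H oxidations are not, whereas the chosen plan uses C–H functionalisation once, with a tether that fixes the site.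
- **Step economy.** The early advantage should be lost to redox steps.

Key step: step 15

Remark: ring atoms keep the numbers C1–C7 of the target in all ring compounds. β is the face of C4–O and α is the opposite face, with C1→C7 drawn clockwise and β towards the viewer. Compound 21 is assumed to be bought enantiopure, and its (R) configuration is the one found in the ester of 27.

## Steps

Step 1
Reactants: 1 (4S)-4-benzyl-3-propanoyl-1,3-oxazolidin-2-one; 2 pent-4-enal
Product: 4 (4S)-4-benzyl-3-[(2S,3R)-3-hydroxy-2-methylhept-6-enoyl]-1,3-oxazolidin-2-one, via Z-boron enolate 3 (not isolated)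
Conditions: Bu2BOTf, Et3N, CH2Cl2, 0 °C; 2, −78 to 0 °C; then H2O2, MeOH, pH 7 buffer, 0 °C
Reagents that add atoms: none
Why: Evans syn aldol; 3 reacts through a Zimmerman–Traxler chair in which the benzyl group blocks one enolate face, which should set C4 (R) and C5 (S) in the syn relationship that becomes trans on the ring.

Step 2
Reactants: 4 syn-aldol imide
Product: 5 (2S,3R)-3-hydroxy-N-methoxy-N,2-dimethylhept-6-enamide
Conditions: MeNH(OMe)·HCl, AlMe3, THF, −10 to 0 °C; then 0.5 M HCl
Reagents that add atoms: N,O-dimethylhydroxylamine hydrochloride, CNOC.Cl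
Why: Weinreb transamidation with an aluminium amide; the free β-hydroxyl guides attack to the exocyclic carbonyl, the auxiliary leaves intact and neither stereocentre is touched.

Step 3
Reactants: 5 hydroxy Weinreb amide
Product: 6 (2S,3R)-3-(tert-butyldimethylsilyloxy)-N-methoxy-N,2-dimethylhept-6-enamide
Conditions: TBSOTf, 2,6-lutidine, CH2Cl2, 0 °C
Reagents that add atoms: tert-butyldimethylsilyl triflate, CC(C)(C)[Si](C)(C)OS(=O)(=O)C(F)(F)F
Why: Routine silyl triflate silylation; the TBS ether stays to the last step and its bulk keeps C4–O pseudo-equatorial in the ring intermediates.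

Step 4
Reactants: 6 silylated Weinreb amide
Product: 7 (4S,5R)-5-(tert-butyldimethylsilyloxy)-4-methylnona-1,8-dien-3-one
Conditions: CH2=CHMgBr, THF, 0 °C; inverse quench into 1 M HCl, 0 °C
Reagents that add atoms: vinylmagnesium bromide, C=C[Mg]Br
Why: Weinreb ketone synthesis; the chelated tetrahedral adduct prevents over-addition, and the inverse acidic quench keeps the released hydroxylamine from adding to the new vinyl ketone.

Step 5
Reactants: 7 dienone
Product: 8 (6R,7S)-6-(tert-butyldimethylsilyloxy)-7-methylcyclohept-2-en-1-one (C6 ketone, C7=C1 alkene, C4 β-OTBS, C5 α-CH3)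
Conditions: second-generation Grubbs catalyst (3 mol %), CH2Cl2 (0.005 M), 40 °C
Reagents that add atoms: none
Why: Ring-closing metathesis; the catalyst loads on the terminal alkene and closes onto the vinyl ketone, a standard way to cyclohept-2-enones, and the neutral conditions leave C5 unepimerised.

Step 6
Reactants: 8 cycloheptenone; 9 ethyl vinyl ether
Product: 11 1-[(1R,6R,7S)-6-(tert-butyldimethylsilyloxy)-1-hydroxy-7-methylcyclohept-2-en-1-yl]ethan-1-one (C6 α-OH, β-acetyl), via enol ether adduct 10 (not isolated)
Conditions: 9, t-BuLi, THF, −78 to 0 °C; 8, −78 °C; then 0.5 M HCl, THF, 0 °C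
Reagents that add atoms: water, O
Why: 1,2-Addition of an α-alkoxyvinyllithium (acetyl anion equivalent) to an enone, then enol ether hydrolysis. In the chair-like conformer with C4–OTBS and C5–CH3 pseudo-equatorial, the reagent should take the equatorial path on the β face, anti to the C5 methyl group, so that C6–OH ends α and cis to that methyl group.

Step 7
Reactants: 11 α-ketol
Product: 12 1-[(1R,6R,7S)-6-(tert-butyldimethylsilyloxy)-7-methyl-1-(triethylsilyloxy)cyclohept-2-en-1-yl]ethan-1-one
Conditions: TESOTf, 2,6-lutidine, CH2Cl2, −78 to 0 °C
Reagents that add atoms: triethylsilyl triflate, CC[Si](CC)(CC)OS(=O)(=O)C(F)(F)F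
Why: Silyl triflate silylation of a tertiary alcohol; it blocks acyloin rearrangement under the basic steps to come and supplies the α-face shield used in step 10.

Step 8
Reactants: 12 silylated methyl ketone; 13 acetaldehyde
Product: 14 1-[(1R,6R,7S)-6-(tert-butyldimethylsilyloxy)-7-methyl-1-(triethylsilyloxy)cyclohept-2-en-1-yl]-3-hydroxybutan-1-one (both carbinol epimers)
Conditions: LiN(i-Pr)2, THF, −78 °C; 13, −78 °C; AcOH quench
Reagents that add atoms: none
Why: Lithium enolate aldol addition; the acetyl CH3 is the only enolisable site because C6 is quaternary, and the new carbinol centre is removed in the next step.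

Step 9
Reactants: 14 aldol
Product: 16 (E)-1-[(1R,6R,7S)-6-(tert-butyldimethylsilyloxy)-7-methyl-1-(triethylsilyloxy)cyclohept-2-en-1-yl]but-2-en-1-one, via mesylate 15 (not isolated)
Conditions: MsCl, Et3N, CH2Cl2, 0 °C; then DBU, 0 °C to rt
Reagents that add atoms: none
Why: Mesylation followed by E1cB elimination; both epimers converge on the thermodynamically preferred E enone.

Step 10
Reactants: 16 dienone
Product: 17 (1S,4R,5S,6S,7S) C1,C7 β-epoxide of 16 (ring numbering; C4 β-OTBS, C5 α-CH3, C6 α-OTES, β-crotonyl)
Conditions: mCPBA, NaHCO3, CH2Cl2, 0 °C to rt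
Reagents that add atoms: 3-chloroperoxybenzoic acid, OOC(=O)c1cccc(Cl)c1
Why: Prilezhaev epoxidation; the peracid picks the ring alkene over the electron-poor enone. In the chair cycloheptene with C4–OTBS, C5–CH3 and the acyl group pseudo-equatorial, C6–OTES is pseudo-axial on the α face and should steer oxygen to the β face.

Step 11
Reactants: 17 β-epoxide
Product: 18 (1R,4R,5S,6S,7S) trans-diol: C1 α-OH, C7 β-OH, C4 β-OTBS, C5 α-CH3, C6 α-OTES, β-(E)-crotonyl
Conditions: HClO4 (cat.), THF–H2O (3:1), 0 °C to rt
Reagents that add atoms: water, O
Why: Acid-catalysed anti opening of an epoxide. Water should attack C1, because C7 is neopentyl-like and positive charge there is disfavoured by the oxygen and acyl groups on C6. Inversion at C1 gives the α-hydroxyl while C7–O stays β.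

Step 12
Reactants: 18 trans-diol; 19 diethylphosphonoacetic acid
Product: 20 C1 (diethoxyphosphoryl)acetate of 18 with free C7 β-OH
Conditions: 19 (1.05 equiv), DIC, DMAP (cat.), CH2Cl2, −20 to 0 °C
Reagents that add atoms: none
Why: Steglich esterification; C1–OH is flanked by a CH2 and C7–OH by the quaternary C6, so one equivalent of activated acid should acylate C1–OH, and migration to the more crowded C7 oxygen would be uphill.

Step 13
Reactants: 20 C1 phosphonoacetate; 21 (R)-2-methylbutanoic acid
Product: 23 C1 (diethoxyphosphoryl)acetate, C7 (R)-2-methylbutanoate of 18, via mixed anhydride 22 (not isolated)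
Conditions: 21, 2,4,6-trichlorobenzoyl chloride, Et3N, toluene, rt; then 20, DMAP, rt to 50 °C
Reagents that add atoms: none
Why: Yamaguchi esterification, suited to hindered secondary alcohols; the acyl-pyridinium route avoids ketene formation, so the α-centre of 21 should be kept, and Et3N is too weak to deprotonate the phosphonoacetate.

Step 14
Reactants: 23 diester
Product: 24 C1 diazo(diethoxyphosphoryl)acetate, C7 (R)-2-methylbutanoate, C4 β-OTBS, C5 α-CH3, C6 α-OTES, β-(E)-crotonyl cycloheptane (1R,4R,5S,6S,7S)
Conditions: LiN(SiMe3)2, THF, −78 °C; 4-acetamidobenzenesulfonyl azide, −78 °C to rt; AcOH quench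
Reagents that add atoms: 4-acetamidobenzenesulfonyl azide, CC(=O)Nc1ccc(cc1)S(=O)(=O)N=[N+]=[N-]
Why: Regitz diazo transfer; the phosphonoacetate CH2 is by far the most acidic site, so one equivalent of base at low temperature leaves the enone and the other ester alone.

Step 15
Reactants: 24 diazophosphonoacetate
Product: 25 trans-fused α-(diethoxyphosphoryl)-γ-butyrolactone (C1 α-O, C2 β-Cα, both Cα epimers; other centres as in 24)
Conditions: Rh2(O2C-n-C7H15)4 (2 mol %), CH2Cl2, 45 °C (sealed tube), slow addition of 24
Reagents that add atoms: none
Why: The electrophilic carboxylate complex of divalent rhodium attacks the diazo carbon, N2 leaves, and the acceptor/acceptor carbenoid inserts into a C–H bond through a concerted three-centre, hydride-transfer-like transition state with retention at carbon. The closest known reaction type is the dirhodium-catalysed 1,5 C–H insertion of cycloalkyl diazo(phosphoryl)acetates to fused α-phosphono-γ-butyrolactones. The lactone closes in the 1,5 mode, with the carbenoid carbon, ester C=O, ester O, C1 and C2 as its five atoms, a size preferred over the four-ring (C1–H) and six-ring (C3–H) options. C2 is set by which diastereotopic hydrogen is replaced: in the twist-chair that keeps C4–OTBS, C5–CH3, the crotonyl group and the C1 ester oxygen pseudo-equatorial (C6–OTES pseudo-axial), the β C2–H is equatorial, gauche to C1–O and exposed, and such carbenoids prefer equatorial C–H bonds, so Cα should end β and the fusion trans, a geometry that a cycloheptane accommodates with little strain. Cα forms as an epimer mixture of no consequence, since it becomes sp2 in step 16. Site selectivity is needed against the other 1,5 position, C7–H, which is deactivated by the inductive pull of its acyloxy group and crowded by the quaternary C6. Chemoselectivity rests on silylation of both hydroxyls (no O–H insertion) and on the electron-poor crotonyl alkene (no cyclopropanation). Carboxylate ligands are chosen because electron-rich carboxamidate complexes release N2 from doubly stabilised diazo esters only sluggishly, and ligand bulk (octanoate, triphenylacetate) is the handle for raising the trans preference.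

Step 16
Reactants: 25 α-phosphono lactone
Product: 26 bis-silylated α-methylene lactone (C4 β-OTBS, C6 α-OTES; 1R,2R,4R,5S,6S,7S)
Conditions: K2CO3, 37% aq. HCHO, THF, 0 °C
Reagents that add atoms: formaldehyde, C=O
Why: Horner–Wadsworth–Emmons olefination; both Cα epimers give the same stabilised anion, and carbonate is strong enough for the doubly activated Cα–H but too weak to enolise the esters or disturb the enone.

Step 17
Reactants: 26 bis-silyl ether
Product: 27 target, (1R,2R,4R,5S,6S,7S) ring configuration, (2R)-2-methylbutanoate
Conditions: HF·pyridine, pyridine, THF, 0 °C to rt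
Reagents that add atoms: none
Why: Fluoride-driven desilylation in a mildly acidic medium removes the TES and TBS groups and avoids the basic conditions that would trigger oxa-Michael addition, acyl migration or acyloin shift.

## Compound list

1 | (4S)-4-benzyl-3-propanoyl-1,3-oxazolidin-2-one | CCC(=O)N1[C@@H](Cc2ccccc2)COC1=O | starting material
2 | pent-4-enal | C=CCCC=O | starting material
3 | Z-dibutylboron enolate of 1 | C/C=C(\OB(CCCC)CCCC)N1[C@@H](Cc2ccccc2)COC1=O | intermediate
4 | syn-aldol imide | C=CCC[C@@H](O)[C@H](C)C(=O)N1[C@@H](Cc2ccccc2)COC1=O | intermediate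
5 | hydroxy Weinreb amide | C=CCC[C@@H](O)[C@H](C)C(=O)N(C)OC | intermediate
6 | TBS-protected Weinreb amide | C=CCC[C@@H](O[Si](C)(C)C(C)(C)C)[C@H](C)C(=O)N(C)OC | intermediate
7 | acyclic dienone | C=CCC[C@@H](O[Si](C)(C)C(C)(C)C)[C@H](C)C(=O)C=C | intermediate
8 | cycloheptenone | C1C[C@@H](O[Si](C)(C)C(C)(C)C)[C@H](C)C(=O)C=C1 | intermediate
9 | ethyl vinyl ether | C=COCC | starting material
10 | enol ether adduct | C1C[C@@H](O[Si](C)(C)C(C)(C)C)[C@H](C)[C@@](O)(C(=C)OCC)C=C1 | intermediate
11 | tertiary α-ketol (acetyl) | C1C[C@@H](O[Si](C)(C)C(C)(C)C)[C@H](C)[C@@](O)(C(C)=O)C=C1 | intermediate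
12 | TES-protected methyl ketone | C1C[C@@H](O[Si](C)(C)C(C)(C)C)[C@H](C)[C@@](O[Si](CC)(CC)CC)(C(C)=O)C=C1 | intermediate
13 | acetaldehyde | CC=O | starting material
14 | aldol (carbinol epimers) | C1C[C@@H](O[Si](C)(C)C(C)(C)C)[C@H](C)[C@@](O[Si](CC)(CC)CC)(C(=O)CC(C)O)C=C1 | intermediate
15 | mesylate of 14 | C1C[C@@H](O[Si](C)(C)C(C)(C)C)[C@H](C)[C@@](O[Si](CC)(CC)CC)(C(=O)CC(C)OS(C)(=O)=O)C=C1 | intermediate
16 | crotonyl cycloheptene | C1C[C@@H](O[Si](C)(C)C(C)(C)C)[C@H](C)[C@@](O[Si](CC)(CC)CC)(C(=O)/C=C/C)C=C1 | intermediate
17 | C1,C7 β-epoxide | O1[C@H]2CC[C@@H](O[Si](C)(C)C(C)(C)C)[C@H](C)[C@@](O[Si](CC)(CC)CC)(C(=O)/C=C/C)[C@@H]12 | intermediate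
18 | C1 α, C7 β trans-diol | O[C@@H]1CC[C@@H](O[Si](C)(C)C(C)(C)C)[C@H](C)[C@@](O[Si](CC)(CC)CC)(C(=O)/C=C/C)[C@H]1O | intermediate
19 | diethylphosphonoacetic acid | OC(=O)CP(=O)(OCC)OCC | starting material
20 | C1 phosphonoacetate, C7–OH | CCOP(=O)(OCC)CC(=O)O[C@@H]1CC[C@@H](O[Si](C)(C)C(C)(C)C)[C@H](C)[C@@](O[Si](CC)(CC)CC)(C(=O)/C=C/C)[C@H]1O | intermediate
21 | (R)-2-methylbutanoic acid | CC[C@@H](C)C(=O)O | starting material
22 | (R)-2-methylbutanoic 2,4,6-trichlorobenzoic anhydride | CC[C@@H](C)C(=O)OC(=O)c1c(Cl)cc(Cl)cc1Cl | intermediate
23 | C1 phosphonoacetate, C7 (R)-2-methylbutanoate | CCOP(=O)(OCC)CC(=O)O[C@@H]1CC[C@@H](O[Si](C)(C)C(C)(C)C)[C@H](C)[C@@](O[Si](CC)(CC)CC)(C(=O)/C=C/C)[C@H]1OC(=O)[C@H](C)CC | intermediate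
24 | C1 diazophosphonoacetate (key-step precursor) | CCOP(=O)(OCC)C(=[N+]=[N-])C(=O)O[C@@H]1CC[C@@H](O[Si](C)(C)C(C)(C)C)[C@H](C)[C@@](O[Si](CC)(CC)CC)(C(=O)/C=C/C)[C@H]1OC(=O)[C@H](C)CC | intermediate
25 | trans-fused α-phosphono lactone (Cα epimers) | CCOP(=O)(OCC)C1C(=O)O[C@@H]2[C@@H]1C[C@@H](O[Si](C)(C)C(C)(C)C)[C@H](C)[C@@](O[Si](CC)(CC)CC)(C(=O)/C=C/C)[C@H]2OC(=O)[C@H](C)CC | intermediate
26 | bis-silylated α-methylene lactone | C=C1C(=O)O[C@@H]2[C@@H]1C[C@@H](O[Si](C)(C)C(C)(C)C)[C@H](C)[C@@](O[Si](CC)(CC)CC)(C(=O)/C=C/C)[C@H]2OC(=O)[C@H](C)CC | intermediate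
27 | CNP0331957.3 | C=C1C(=O)O[C@@H]2[C@@H]1C[C@@H](O)[C@H](C)[C@@](O)(C(=O)/C=C/C)[C@H]2OC(=O)[C@H](C)CC | target

## Step count and least certain steps

Total: 17 steps. Longest linear sequence: 17 steps (1 and 2 to 27). Compounds 9, 13, 19 and 21 are purchased and enter directly.

**Step 15 (key step).**
- *Risk:* the most likely failure is insertion into the α (pseudo-axial) C2–H, which would give the cis fusion, because a cycloheptane is conformationally loose. The second concern is slow nitrogen loss from the doubly stabilised diazo ester, which leaves time for carbene dimerisation or capture of adventitious water.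
- *Fallback:* it sets out from 18, keeps the same bond construction, and changes both the carbene class and the methylenation chemistry. Acetoacetylation of C1–OH with 2,2,6-trimethyl-4H-1,3-dioxin-4-one in hot toluene gives the C1 acetoacetate F1. Diazo transfer with Et3N and the sulfonyl azide gives the C1 diazoacetoacetate F2. Yamaguchi acylation of C7–OH with 21 gives the fully acylated diazoacetoacetate F3. Its more electrophilic keto-carbenoid should insert at lower temperature with bulky dirhodium carboxylates and give the α-acetyl lactone F4. Deacetylative methylenation with paraformaldehyde and K2CO3 comes back to the route at 26.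

**Step 6.**
- *Risk:* poor facial selectivity in the addition to a flexible seven-ring enone, together with some enolisation, because the two carbonyl faces differ only in torsional terms and in the nearby methyl group.
- *Fallback:* it sets out from 5 and fixes C6 in the open chain by chelation. Excess 1-ethoxyvinyllithium converts 5 into the β-hydroxy α-ethoxy enone F5. Excess vinylmagnesium bromide adds through the six-membered magnesium alkoxide chelate, in which C5–CH3 and the C4 chain lie on one face and the nucleophile enters from the other, to give the diol enol ether F6. Mild acid gives the dihydroxy methyl ketone F7. TBSCl and imidazole silylate only the secondary hydroxyl to give the mono-TBS diene F8, and ring-closing metathesis comes back to the route at 11.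

**Step 10.**
- *Risk:* poor facial selectivity if the ring populates a conformer in which C6–OTES no longer covers the α face, and slow epoxidation of an inductively deactivated alkene, which would let Baeyer–Villiger-type oxidation at the α-silyloxy ketone compete.
- *Fallback:* it sets out from 12 and delivers oxygen from a hydroxyl placed on the β face. Reduction with NaBH4 and CeCl3 gives the secondary alcohol F9. VO(acac)2 with t-BuOOH, bound to this homoallylic hydroxyl on the β substituent, gives the β-epoxy alcohol F10. Dess–Martin oxidation gives the epoxy methyl ketone F11. The aldol addition of step 8 gives the epoxy aldol F12, and the mesylation and elimination of step 9 come back to the route at 17.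

**Step 11.**
- *Risk:* loss of the tertiary TES group in aqueous acid, and to a lesser degree attack of water at C7.
- *Fallback:* it sets out from 17 and accepts the silyl loss. Longer exposure to aqueous acid gives the C1,C6,C7-triol F13. Selective Steglich coupling with 19 gives the C1 phosphonoacetate diol F14. Yamaguchi acylation with 21, which is easier next to a free tertiary hydroxyl that does not itself acylate, gives the diester ketol F15. TESOTf with 2,6-lutidine comes back to the route at 23.

**Step 13.**
- *Risk:* slow acylation of the neopentyl-like C7–OH, so that long exposure to amine bases allows side reactions at the acidic phosphonoacetate CH2 and partial epimerisation of the activated acid.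
- *Fallback:* it sets out from 18 and changes the order of events. TESCl and imidazole silylate the open C1–OH to give the C1 TES ether F16. Forcing acylation of C7–OH with the anhydride of 21 and DMAP gives the C7 ester F17. PPTS in MeOH removes the secondary TES group selectively to give the C1 alcohol F18, and Steglich coupling with 19 comes back to the route at 23.

## Further compounds

F1 | step 15 | C1 acetoacetate of 18, C7–OH free | CC(=O)CC(=O)O[C@@H]1CC[C@@H](O[Si](C)(C)C(C)(C)C)[C@H](C)[C@@](O[Si](CC)(CC)CC)(C(=O)/C=C/C)[C@H]1O
F2 | step 15 | C1 diazoacetoacetate, C7–OH free | CC(=O)C(=[N+]=[N-])C(=O)O[C@@H]1CC[C@@H](O[Si](C)(C)C(C)(C)C)[C@H](C)[C@@](O[Si](CC)(CC)CC)(C(=O)/C=C/C)[C@H]1O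
F3 | step 15 | C1 diazoacetoacetate, C7 (R)-2-methylbutanoate | CC(=O)C(=[N+]=[N-])C(=O)O[C@@H]1CC[C@@H](O[Si](C)(C)C(C)(C)C)[C@H](C)[C@@](O[Si](CC)(CC)CC)(C(=O)/C=C/C)[C@H]1OC(=O)[C@H](C)CC
F4 | step 15 | trans-fused α-acetyl lactone (Cα epimers) | CC(=O)C1C(=O)O[C@@H]2[C@@H]1C[C@@H](O[Si](C)(C)C(C)(C)C)[C@H](C)[C@@](O[Si](CC)(CC)CC)(C(=O)/C=C/C)[C@H]2OC(=O)[C@H](C)CC
F5 | step 6 | (4S,5R)-2-ethoxy-5-hydroxy-4-methylnona-1,8-dien-3-one | C=CCC[C@@H](O)[C@H](C)C(=O)C(=C)OCC
F6 | step 6 | acyclic diol enol ether (C6 set by chelation) | C=CCC[C@@H](O)[C@H](C)[C@@](O)(C(=C)OCC)C=C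
F7 | step 6 | acyclic dihydroxy methyl ketone | C=CCC[C@@H](O)[C@H](C)[C@@](O)(C(C)=O)C=C
F8 | step 6 | acyclic C4 TBS ether, tertiary OH free | C=CCC[C@@H](O[Si](C)(C)C(C)(C)C)[C@H](C)[C@@](O)(C(C)=O)C=C
F9 | step 10 | secondary alcohol from 12 (carbinol epimers) | C1C[C@@H](O[Si](C)(C)C(C)(C)C)[C@H](C)[C@@](O[Si](CC)(CC)CC)(C(C)O)C=C1
F10 | step 10 | β-epoxy alcohol | O1[C@H]2CC[C@@H](O[Si](C)(C)C(C)(C)C)[C@H](C)[C@@](O[Si](CC)(CC)CC)(C(C)O)[C@@H]12
F11 | step 10 | β-epoxy methyl ketone | O1[C@H]2CC[C@@H](O[Si](C)(C)C(C)(C)C)[C@H](C)[C@@](O[Si](CC)(CC)CC)(C(C)=O)[C@@H]12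
F12 | step 10 | β-epoxy aldol (carbinol epimers) | O1[C@H]2CC[C@@H](O[Si](C)(C)C(C)(C)C)[C@H](C)[C@@](O[Si](CC)(CC)CC)(C(=O)CC(C)O)[C@@H]12
F13 | step 11 | C1,C6,C7-triol, C4 β-OTBS | O[C@@H]1CC[C@@H](O[Si](C)(C)C(C)(C)C)[C@H](C)[C@@](O)(C(=O)/C=C/C)[C@H]1O
F14 | step 11 | C1 phosphonoacetate, C6 and C7 hydroxyls free | CCOP(=O)(OCC)CC(=O)O[C@@H]1CC[C@@H](O[Si](C)(C)C(C)(C)C)[C@H](C)[C@@](O)(C(=O)/C=C/C)[C@H]1O
F15 | step 11 | C1 phosphonoacetate, C7 (R)-2-methylbutanoate, C6–OH free | CCOP(=O)(OCC)CC(=O)O[C@@H]1CC[C@@H](O[Si](C)(C)C(C)(C)C)[C@H](C)[C@@](O)(C(=O)/C=C/C)[C@H]1OC(=O)[C@H](C)CC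
F16 | step 13 | C1 TES ether of 18, C7–OH free | CC[Si](CC)(CC)O[C@@H]1CC[C@@H](O[Si](C)(C)C(C)(C)C)[C@H](C)[C@@](O[Si](CC)(CC)CC)(C(=O)/C=C/C)[C@H]1O
F17 | step 13 | C1 TES ether, C7 (R)-2-methylbutanoate | CC[Si](CC)(CC)O[C@@H]1CC[C@@H](O[Si](C)(C)C(C)(C)C)[C@H](C)[C@@](O[Si](CC)(CC)CC)(C(=O)/C=C/C)[C@H]1OC(=O)[C@H](C)CC
F18 | step 13 | C1 alcohol, C7 (R)-2-methylbutanoate | O[C@@H]1CC[C@@H](O[Si](C)(C)C(C)(C)C)[C@H](C)[C@@](O[Si](CC)(CC)CC)(C(=O)/C=C/C)[C@H]1OC(=O)[C@H](C)CC
A1 | alternative 1 | cyclohept-4-enone with C4 ketone, C1=C7 alkene, C2 β-CH2CH2OPMB arm, C5 α-methyl, C6 spiro-acetonide (C6–O α) | O=C1C[C@H](CCOCc2ccc(OC)cc2)C=C[C@]3(COC(C)(C)O3)[C@H]1C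
A2 | alternative 2 | 8-oxabicyclo[3.2.1]oct-6-en-3-one with equatorial C7 (1-phenylethoxy), equatorial C5 methyl and the methyl acetate arm on C2 | [C@H]12C(CC(=O)OC)=C[C@H](O1)[C@@H](C)C(=O)[C@H]2O[C@@H](C)c3ccccc3
A3 | alternative 3 | (2S,5S)-trans-dihydrocarvone | O=C1[C@@H](C)CC[C@H](C(C)=C)C1
A4 | alternative 3 | (2S,5S)-trans-2-methyl-5-(prop-1-en-2-yl)cycloheptan-1-one | O=C1[C@@H](C)CC[C@H](C(C)=C)CC1
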